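**Strategy**

Ring A of the chroman-2-one has the oxygen pattern of a cyclised polyketide: the ketone carbon of the 8-acyl group and C8a are 1,3-related across C8, the signature of a Claisen condensation, so the C8–C8a bond is the one disconnected. In the forward sense a 4-methoxy-2-pyrone, carrying the finished C4 stereocentre on its C3 substituent and a 2-oxo-4-phenylbutyl chain at C6, is opened by methoxide at its lactone carbonyl and recloses through carbon, which delivers the complete 8-acyl-5,7,8a-trioxygenated ring A in one operation. The pyrone methyl ether becomes the C5 ether, so only the C8a hydroxyl can lactonise afterwards. The stereocentre comes from an iminium-catalysed Michael addition.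

Key step: step 6

Assumption: the sense of induction in step 1 is taken from the usual shielding model for diarylprolinol silyl ether iminium ions; should the adduct prove to be the R enantiomer, the (R)-catalyst would be used and nothing else changes. Locants C4, C4a, C5, C7, C8 and C8a are those of the chroman-2-one target throughout.

**Route**

Step 1
Reactants: 1 4-hydroxy-6-methyl-2H-pyran-2-one; 2 (E)-3-(4-methoxyphenyl)prop-2-enal
Product: 4 (4S)-2-hydroxy-4-(4-methoxyphenyl)-7-methyl-3,4-dihydro-2H,5H-pyrano[4,3-b]pyran-5-one (lactol; both C2 epimers), via open-chain Michael aldehyde 3 (not isolated)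
Conditions: (S)-2-[diphenyl(trimethylsilyloxy)methyl]pyrrolidine (10 mol%), CH2Cl2, rt
Reagents that add atoms: none
Why: Iminium-ion catalysis (organocatalytic Michael addition followed by hemiacetalisation): C3 of the hydroxypyrone adds to the β-carbon of the E-configured iminium ion on the face left open by the diphenyl(silyloxy)methyl group of the (S)-catalyst, which should set C4 as S, and the pyrone hydroxyl then traps the aldehyde as the lactol.

Step 2
Reactants: 4 (4S)-2-hydroxy-4-(4-methoxyphenyl)-7-methyl-3,4-dihydro-2H,5H-pyrano[4,3-b]pyran-5-one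
Product: 6 methyl (S)-3-(4-hydroxy-6-methyl-2-oxo-2H-pyran-3-yl)-3-(4-methoxyphenyl)propanoate, via enol lactone 5 (not isolated)
Conditions: Dess–Martin periodinane (1.2 equiv), CH2Cl2, 0 °C to rt; then MeOH, Et3N, rt
Reagents that add atoms: methanol, CO
Why: Dess–Martin oxidation of a lactol to a lactone followed by transesterification: the enol lactone is an activated ester whose leaving group is the acidic pyrone enol, so methanol should open it at the δ-lactone carbonyl under mild base while the vinylogous pyrone lactone and the stereocentre, which is β to both carbonyls, stay untouched.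

Step 3
Reactants: 6 methyl (S)-3-(4-hydroxy-6-methyl-2-oxo-2H-pyran-3-yl)-3-(4-methoxyphenyl)propanoate
Product: 7 methyl (S)-3-(4-methoxy-6-methyl-2-oxo-2H-pyran-3-yl)-3-(4-methoxyphenyl)propanoate
Conditions: Me2SO4 (1.2 equiv), K2CO3 (1.5 equiv), acetone, reflux
Reagents that add atoms: dimethyl sulfate, COS(=O)(=O)OC
Why: O-Alkylation of the pyronate (Williamson-type ether synthesis) with the hard electrophile dimethyl sulfate in acetone is the usual way from 4-hydroxy- to 4-methoxy-2-pyrones, and neither the methyl ester nor the stereocentre should react under carbonate.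

Step 4
Reactants: 7 methyl (S)-3-(4-methoxy-6-methyl-2-oxo-2H-pyran-3-yl)-3-(4-methoxyphenyl)propanoate; 8 3-phenylpropanal
Product: 9 methyl (3S)-3-[6-(2-hydroxy-4-phenylbutyl)-4-methoxy-2-oxo-2H-pyran-3-yl]-3-(4-methoxyphenyl)propanoate (both carbinol epimers)
Conditions: LiN(SiMe3)2 (1.1 equiv), THF, −78 °C; then 8 (1.3 equiv), −78 °C; aq NH4Cl
Reagents that add atoms: none
Why: Vinylogous aldol addition: lithium amides remove a proton from the C6 methyl group of 4-methoxy-2-pyrones to give a delocalised anion that adds to aldehydes at −78 °C; LiN(SiMe3)2 should deprotonate this far more acidic position in preference to the β-branched ester arm, the aldehyde outruns every ester electrophile, one equivalent of base suffices because the product is an alkoxide, and the new carbinol centre (formed without control) disappears in the next step.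

Step 5
Reactants: 9 methyl (3S)-3-[6-(2-hydroxy-4-phenylbutyl)-4-methoxy-2-oxo-2H-pyran-3-yl]-3-(4-methoxyphenyl)propanoate
Product: 10 methyl (S)-3-(4-methoxyphenyl)-3-[4-methoxy-2-oxo-6-(2-oxo-4-phenylbutyl)-2H-pyran-3-yl]propanoate
Conditions: Dess–Martin periodinane (1.3 equiv), CH2Cl2, 0 °C to rt
Reagents that add atoms: none
Why: Dess–Martin oxidation of the secondary alcohol should give the β-keto pyrone under neutral conditions that neither dehydrate the aldol nor touch the C4 stereocentre.

Step 6
Reactants: 10 methyl (S)-3-(4-methoxyphenyl)-3-[4-methoxy-2-oxo-6-(2-oxo-4-phenylbutyl)-2H-pyran-3-yl]propanoate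
Product: 12 methyl (S)-3-[2,4-dihydroxy-6-methoxy-3-(3-phenylpropanoyl)phenyl]-3-(4-methoxyphenyl)propanoate, via ring-opened diketo diester 11 (not isolated)
Conditions: Mg(OMe)2 (4 equiv), MeOH, reflux; then 1 M HCl, 0 °C
Reagents that add atoms: none
Why: Methoxide adds to the lactone carbonyl of the pyrone and the ring opens to diester 11, in which the new methyl ester (the future C8a) and the diketone chain remain on the same side of the surviving enol ether C=C bond; the magnesium-chelated carbanion between the two ketones (the future C8) attacks that ester, methoxide is expelled and the cyclic triketone enolises irreversibly to the benzene ring. The closest known reaction type is the magnesium methoxide recyclisation of 6-(2-oxoalkyl)-4-oxygenated 2-pyrones and of open-chain 3,5,7-triketo esters to acylphloroglucinols, the laboratory counterpart of the polyketide Claisen cyclisation. Ring A is closed by a 6-exo-trig acyl substitution in which the diketonate carbon is the nucleophile and the ester C=O lies outside the forming ring. No stereocentre is made, and the one at C4 is β to the ester of the arm and not acidic, so it should pass through unchanged. The step needs carbon acylation instead of an aldol closure and a fixed oxygen pattern: pyrone C3 is fully substituted and held in the enol ether, so an aldol ring through C3 could never aromatise, the magnesium chelate favours attack through carbon over closure through oxygen to a 4-pyranone, and the 4-methoxy group, which could only be exchanged for another methoxy group in this medium, ends up as the C5 methyl ether and leaves the C8a hydroxyl as the only free phenol beside the arm. The ester of the arm is a methyl ester to match the medium and sits across the enol ether double bond from the only methylene that could reach it, so a competing Dieckmann-type closure is geometrically excluded.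

Step 7
Reactants: 12 methyl (S)-3-[2,4-dihydroxy-6-methoxy-3-(3-phenylpropanoyl)phenyl]-3-(4-methoxyphenyl)propanoate
Product: 13 (S)-7-hydroxy-5-methoxy-4-(4-methoxyphenyl)-8-(3-phenylpropanoyl)chroman-2-one
Conditions: p-TsOH·H2O (10 mol%), toluene, 80 °C
Reagents that add atoms: none
Why: Acid-catalysed intramolecular transesterification (lactonisation) should close the six-membered lactone on the C8a hydroxyl, the only one within reach because the C5 oxygen is methylated and the C7 hydroxyl is para to the arm, and the mild acid should not ionise the doubly benzylic C4–C4a bond.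

Step 8
Reactants: 13 (S)-7-hydroxy-5-methoxy-4-(4-methoxyphenyl)-8-(3-phenylpropanoyl)chroman-2-one
Product: 14 (S)-5,7-dihydroxy-4-(4-hydroxyphenyl)-8-(3-phenylpropanoyl)chroman-2-one (target)
Conditions: BBr3 (6 equiv), CH2Cl2, −78 °C to rt; ice-water
Reagents that add atoms: none
Why: Lewis-acid cleavage of aryl methyl ethers by BBr3 (boron coordination, then bromide attack on the methyl group) should free both phenols while the aryl lactone and the chelated aryl ketone survive; quenching with ice-water and avoiding alcohols and base keeps the lactone closed, so it cannot re-form on the newly freed C5 hydroxyl.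

**Compound list**

1 | 4-hydroxy-6-methyl-2H-pyran-2-one | CC1=CC(O)=CC(=O)O1 | starting material
2 | (E)-3-(4-methoxyphenyl)prop-2-enal | COc1ccc(/C=C/C=O)cc1 | starting material
3 | (S)-3-(4-hydroxy-6-methyl-2-oxo-2H-pyran-3-yl)-3-(4-methoxyphenyl)propanal (open-chain Michael aldehyde; not isolated) | O=CC[C@@H](c1ccc(OC)cc1)C1=C(O)C=C(C)OC1=O | intermediate
4 | (4S)-2-hydroxy-4-(4-methoxyphenyl)-7-methyl-3,4-dihydro-2H,5H-pyrano[4,3-b]pyran-5-one (lactol; both C2 epimers) | OC1C[C@@H](c2ccc(OC)cc2)C2=C(O1)C=C(C)OC2=O | intermediate
5 | (S)-4-(4-methoxyphenyl)-7-methyl-3,4-dihydro-2H,5H-pyrano[4,3-b]pyran-2,5-dione (enol lactone; not isolated) | O=C1C[C@@H](c2ccc(OC)cc2)C2=C(O1)C=C(C)OC2=O | intermediate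
6 | methyl (S)-3-(4-hydroxy-6-methyl-2-oxo-2H-pyran-3-yl)-3-(4-methoxyphenyl)propanoate | COC(=O)C[C@@H](c1ccc(OC)cc1)C1=C(O)C=C(C)OC1=O | intermediate
7 | methyl (S)-3-(4-methoxy-6-methyl-2-oxo-2H-pyran-3-yl)-3-(4-methoxyphenyl)propanoate | COC(=O)C[C@@H](c1ccc(OC)cc1)C1=C(OC)C=C(C)OC1=O | intermediate
8 | 3-phenylpropanal | O=CCCc1ccccc1 | starting material
9 | methyl (3S)-3-[6-(2-hydroxy-4-phenylbutyl)-4-methoxy-2-oxo-2H-pyran-3-yl]-3-(4-methoxyphenyl)propanoate (both carbinol epimers) | COC(=O)C[C@@H](c1ccc(OC)cc1)C1=C(OC)C=C(CC(O)CCc2ccccc2)OC1=O | intermediate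
10 | methyl (S)-3-(4-methoxyphenyl)-3-[4-methoxy-2-oxo-6-(2-oxo-4-phenylbutyl)-2H-pyran-3-yl]propanoate | COC(=O)C[C@@H](c1ccc(OC)cc1)C1=C(OC)C=C(CC(=O)CCc2ccccc2)OC1=O | intermediate
11 | dimethyl (S,E)-2-(1-methoxy-3,5-dioxo-7-phenylheptylidene)-3-(4-methoxyphenyl)pentanedioate (ring-opened diketo diester; not isolated) | COC(=O)C[C@@H](c1ccc(OC)cc1)/C(C(=O)OC)=C(\OC)CC(=O)CC(=O)CCc1ccccc1 | intermediate
12 | methyl (S)-3-[2,4-dihydroxy-6-methoxy-3-(3-phenylpropanoyl)phenyl]-3-(4-methoxyphenyl)propanoate | COC(=O)C[C@@H](c1ccc(OC)cc1)c1c(OC)cc(O)c(C(=O)CCc2ccccc2)c1O | intermediate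
13 | (S)-7-hydroxy-5-methoxy-4-(4-methoxyphenyl)-8-(3-phenylpropanoyl)chroman-2-one | O=C1C[C@@H](c2ccc(OC)cc2)c2c(OC)cc(O)c(C(=O)CCc3ccccc3)c2O1 | intermediate
14 | (S)-5,7-dihydroxy-4-(4-hydroxyphenyl)-8-(3-phenylpropanoyl)chroman-2-one | O=C1C[C@@H](c2ccc(O)cc2)c2c(O)cc(O)c(C(=O)CCc3ccccc3)c2O1 | target

**Step count**

Total step count: 8. Longest linear sequence: 8 steps (1 to 14).

**Steps most likely to fail**

Step 6 (pyrone opening and Claisen recyclisation). The β-keto pyrone may first be converted into its anion, which resists methoxide attack, so that addition at C6 or C4 stays reversible and unproductive. The opened triketo ester may also close through oxygen to a 4-pyranone, or lose the geometry of its enol ether and then cyclise onto the ester of the arm. The fallback takes the aromatic ring ready-made and forms the C4–C4a bond instead; it sets out from compound 2 and comes back to the route at compound 13. The purchased dihydrochalcone 1-(2,6-dihydroxy-4-methoxyphenyl)-3-phenylpropan-1-one F1 would be added to enal 2 under the iminium catalysis of step 1, as a Friedel–Crafts-type conjugate addition of an electron-rich phenol followed by hemiacetalisation, with the same facial sense. Its two nucleophilic ring carbons are equivalent, and the only hydroxyl beside the new bond is the one next to the acyl group, so the chromanol 1-[(4S)-2,7-dihydroxy-5-methoxy-4-(4-methoxyphenyl)-3,4-dihydro-2H-chromen-8-yl]-3-phenylpropan-1-one F2 should form as one constitutional isomer. Oxidation of this lactol with Dess–Martin periodinane would give lactone 13.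

Step 4 (lithiation and aldol addition in the presence of the ester arm). Partial enolisation of the ester, attack of the lithiated pyrone on the ester of a second molecule, or quenching of the anion by the enolisable aldehyde may lower the conversion. The fallback puts the keto chain on before the ester exists; it sets out from compound 1 and comes back at compound 10. The dianion of 1 (LiN(iPr)2, 3 equiv, THF, −78 to 0 °C) would be acylated at the methyl group with methyl 3-phenylpropanoate to give 4-hydroxy-6-(2-oxo-4-phenylbutyl)-2H-pyran-2-one F3. The chemistry of steps 1 and 2 is then repeated on it: iminium-catalysed Michael addition to 2 should give the lactol (4S)-2-hydroxy-4-(4-methoxyphenyl)-7-(2-oxo-4-phenylbutyl)-3,4-dihydro-2H,5H-pyrano[4,3-b]pyran-5-one F4, Dess–Martin oxidation the enol lactone (S)-4-(4-methoxyphenyl)-7-(2-oxo-4-phenylbutyl)-3,4-dihydro-2H,5H-pyrano[4,3-b]pyran-2,5-dione F5, and methanolysis the ester methyl (S)-3-[4-hydroxy-2-oxo-6-(2-oxo-4-phenylbutyl)-2H-pyran-3-yl]-3-(4-methoxyphenyl)propanoate F6. Methylation of the pyrone hydroxyl alone under Mitsunobu conditions (PPh3, diisopropyl azodicarboxylate, MeOH, THF), which leave the much less acidic keto methylene untouched, would reach 10.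

Step 3 (O-methylation of the pyronate). Alkylation of the ambident anion at the lactone carbonyl oxygen would give the isomeric 2-methoxy-4-pyranone, and the hindered 4-oxygen may react slowly. The fallback reverses the roles and makes the alcohol the electrophile; it sets out from compound 6 and comes back at compound 7. A Mitsunobu reaction with methanol (PPh3, diisopropyl azodicarboxylate, THF, 0 °C to rt) alkylates the acidic 4-hydroxyl through the alkoxyphosphonium ion, a mode known to give 4-alkoxy-2-pyrones; no new compound is made (F0).

**Further compounds**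

F1 | step 6 | 1-(2,6-dihydroxy-4-methoxyphenyl)-3-phenylpropan-1-one | COc1cc(O)c(C(=O)CCc2ccccc2)c(O)c1
F2 | step 6 | 1-[(4S)-2,7-dihydroxy-5-methoxy-4-(4-methoxyphenyl)-3,4-dihydro-2H-chromen-8-yl]-3-phenylpropan-1-one | OC1C[C@@H](c2ccc(OC)cc2)c2c(OC)cc(O)c(C(=O)CCc3ccccc3)c2O1
F3 | step 4 | 4-hydroxy-6-(2-oxo-4-phenylbutyl)-2H-pyran-2-one | O=C(CCc1ccccc1)CC1=CC(O)=CC(=O)O1
F4 | step 4 | (4S)-2-hydroxy-4-(4-methoxyphenyl)-7-(2-oxo-4-phenylbutyl)-3,4-dihydro-2H,5H-pyrano[4,3-b]pyran-5-one | OC1C[C@@H](c2ccc(OC)cc2)C2=C(O1)C=C(CC(=O)CCc3ccccc3)OC2=O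
F5 | step 4 | (S)-4-(4-methoxyphenyl)-7-(2-oxo-4-phenylbutyl)-3,4-dihydro-2H,5H-pyrano[4,3-b]pyran-2,5-dione | O=C1C[C@@H](c2ccc(OC)cc2)C2=C(O1)C=C(CC(=O)CCc3ccccc3)OC2=O
F6 | step 4 | methyl (S)-3-[4-hydroxy-2-oxo-6-(2-oxo-4-phenylbutyl)-2H-pyran-3-yl]-3-(4-methoxyphenyl)propanoate | COC(=O)C[C@@H](c1ccc(OC)cc1)C1=C(O)C=C(CC(=O)CCc2ccccc2)OC1=O
F0 | step 3 | none | none
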